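**Retrosynthetic overview**
- The acid comes from its methyl ester. The 1,2-dioxane is opened at C3–O (intramolecular oxa-Michael) and at C6–O (SN2 perhydrolysis of a threo C6 triflate, inversion), leading back to a 6-hydroxy-(E)-enoate.
- The enoate comes from a lactol by stabilised Wittig olefination. The (7Z,9E)-diene comes from a C17 phosphonium ylide and (E)-hepta-2,6-dienal (Z-selective Wittig).
- The threo C6 carbinol comes from a trans-THF aldehyde and an acetal-bearing Grignard reagent (chelation control).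
- The trans-THF comes from an (R)-bishomoallylic alcohol by cobalt-catalysed aerobic oxidative cyclisation; that alcohol comes from (S)-1,2-epoxyhex-5-ene and a 6-chlorohexyl Grignard reagent.
- Ring order: THF first (step 2), 1,2-dioxane last (step 10).

Assumption: (S)-1,2-epoxyhex-5-ene, the dioxanylethyl Grignard solution and Co(modp)2 are bought as such; skeleton positions C1–C24 are counted from the carboxyl carbon.

**Step 1**
Reactants: 1 1-bromo-6-chlorohexane; 2 (2S)-2-(but-3-en-1-yl)oxirane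
Product: 4 (5R)-12-chlorododec-1-en-5-ol, via (6-chlorohexyl)magnesium bromide 3 (not isolated)
Conditions: Mg, THF, 35 °C; then CuI (10 mol%), 2, THF, –30 → 0 °C; water work-up
Reagents that add atoms: none
Why: Magnesium inserts selectively into the C–Br bond and the copper-catalysed Grignard opening of the terminal epoxide is an SN2 attack at the unsubstituted CH2, so the epoxide stereocentre is untouched and becomes the (R)-carbinol C10 (the descriptor changes only through CIP priorities).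

**Step 2**
Reactants: 4 (5R)-12-chlorododec-1-en-5-ol
Product: 5 [(2S,5R)-5-(7-chloroheptyl)oxolan-2-yl]methanol
Conditions: Co(modp)2 [Co(C12H18NO4)2, cobalt bis(1-morpholinocarbamoyl-4,4-dimethylpentane-1,3-dionate), divalent cobalt] (10 mol%), O2 (1 atm), tBuOOH (10 mol%), 4 Å MS, iPrOH, 55 °C
Reagents that add atoms: dioxygen, O=O
Why: The Mukaiyama aerobic oxidative cyclisation of a pent-4-en-1-ol closes the THF ring with very high 2,5-trans selectivity, so the existing C10 centre sets the new C7 centre as S and the terminal carbon emerges as the primary alcohol.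

**Step 3**
Reactants: 5 [(2S,5R)-5-(7-chloroheptyl)oxolan-2-yl]methanol
Product: 6 (2S,5R)-5-(7-chloroheptyl)oxolane-2-carbaldehyde
Conditions: Dess–Martin periodinane, CH2Cl2, 0 °C → rt; used directly
Reagents that add atoms: none
Why: Dess–Martin oxidation gives the α-alkoxy aldehyde under near-neutral conditions that do not epimerise C7 and leave the alkyl chloride untouched.

**Step 4**
Reactants: 6 (2S,5R)-5-(7-chloroheptyl)oxolane-2-carbaldehyde; 7 [2-(1,3-dioxan-2-yl)ethyl]magnesium bromide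
Product: 8 (1S)-1-[(2S,5R)-5-(7-chloroheptyl)oxolan-2-yl]-3-(1,3-dioxan-2-yl)propan-1-ol
Conditions: MgBr2·OEt2 (3 equiv), CH2Cl2, –78 °C; then 7 (0.5 M in THF, 1.5 equiv), –78 °C; water work-up
Reagents that add atoms: none
Why: This is a chelation-controlled (Cram chelate) Grignard addition in which magnesium bridges the ring oxygen and the carbonyl oxygen and the nucleophile enters past the small α-hydrogen, giving the threo (6S,7S) carbinol, with the minor erythro epimer removed by chromatography.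

**Step 5**
Reactants: 8 (1S)-1-[(2S,5R)-5-(7-chloroheptyl)oxolan-2-yl]-3-(1,3-dioxan-2-yl)propan-1-ol
Product: 10 (7-{(2R,5S)-5-[(1S)-3-(1,3-dioxan-2-yl)-1-hydroxypropyl]oxolan-2-yl}heptyl)triphenylphosphonium iodide, via primary iodide 9 (not isolated)
Conditions: NaI (3 equiv), PPh3 (2 equiv), MeCN, reflux
Reagents that add atoms: sodium iodide, [Na+].[I-]; triphenylphosphine, c1ccc(cc1)P(c1ccccc1)c1ccccc1
Why: Finkelstein exchange of the primary chloride followed by SN2 quaternisation of triphenylphosphine gives the phosphonium salt under neutral conditions that leave the secondary alcohol, the acetal and all stereocentres alone.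

**Step 6**
Reactants: 11 pent-4-enal; 12 2-(triphenyl-λ5-phosphanylidene)acetaldehyde
Product: 13 (2E)-hepta-2,6-dienal
Conditions: toluene, 80 °C
Reagents that add atoms: none
Why: Wittig olefination of an aliphatic aldehyde with the stabilised formyl ylide gives the (E)-enal selectively.

**Step 7**
Reactants: 10 (7-{(2R,5S)-5-[(1S)-3-(1,3-dioxan-2-yl)-1-hydroxypropyl]oxolan-2-yl}heptyl)triphenylphosphonium iodide; 13 (2E)-hepta-2,6-dienal
Product: 15 (1S)-3-(1,3-dioxan-2-yl)-1-{(2S,5R)-5-[(7Z,9E)-tetradeca-7,9,13-trien-1-yl]oxolan-2-yl}propan-1-ol, via sodium alkoxide ylide 14 (not isolated)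
Conditions: NaN(SiMe3)2 (2.1 equiv), THF, –78 → 0 °C; then 13, –78 °C → rt; water work-up
Reagents that add atoms: none
Why: A lithium-free Wittig olefination of the non-stabilised ylide (the second equivalent of base covers the free hydroxyl) forms the new C17=C18 bond Z under kinetic control while the E-alkene of the enal is carried through unchanged, giving the (7Z,9E)-diene.

**Step 8**
Reactants: 15 (1S)-3-(1,3-dioxan-2-yl)-1-{(2S,5R)-5-[(7Z,9E)-tetradeca-7,9,13-trien-1-yl]oxolan-2-yl}propan-1-ol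
Product: 17 (5S)-5-{(2S,5R)-5-[(7Z,9E)-tetradeca-7,9,13-trien-1-yl]oxolan-2-yl}oxolan-2-ol (anomer mixture), via open hydroxy aldehyde 16 (not isolated)
Conditions: 1 M HCl, THF, rt
Reagents that add atoms: water, O
Why: Acid-catalysed acetal hydrolysis releases the C3 aldehyde, which is captured by the C6 hydroxyl as the five-membered lactol, and the unactivated diene and alkenes tolerate dilute acid at room temperature.

**Step 9**
Reactants: 17 (5S)-5-{(2S,5R)-5-[(7Z,9E)-tetradeca-7,9,13-trien-1-yl]oxolan-2-yl}oxolan-2-ol; 18 methyl 2-(triphenyl-λ5-phosphanylidene)acetate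
Product: 19 methyl (2E,6S)-6-hydroxy-6-{(2S,5R)-5-[(7Z,9E)-tetradeca-7,9,13-trien-1-yl]oxolan-2-yl}hex-2-enoate
Conditions: PhCO2H (10 mol%), toluene, 50 °C
Reagents that add atoms: none
Why: Wittig olefination of the lactol through its open hydroxy-aldehyde form 16 with a stabilised ylide gives the (E)-enoate without touching any stereocentre.

**Step 10**
Reactants: 19 methyl (2E,6S)-6-hydroxy-6-{(2S,5R)-5-[(7Z,9E)-tetradeca-7,9,13-trien-1-yl]oxolan-2-yl}hex-2-enoate
Product: 22 methyl 2-[(3R,6R)-6-{(2S,5R)-5-[(7Z,9E)-tetradeca-7,9,13-trien-1-yl]oxolan-2-yl}-1,2-dioxan-3-yl]acetate, via triflate 20 (not isolated), via hydroperoxide 21 (not isolated)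
Conditions: Tf2O (1.2 equiv), 2,6-lutidine (1.5 equiv), CH2Cl2, –78 °C; then transfer into anhydrous H2O2 in Et2O (15 equiv), KOtBu (3 equiv), 18-crown-6 (10 mol%), THF, –40 → 0 °C; chromatography to remove the minor cis isomer
Reagents that add atoms: hydrogen peroxide, OO
Why: Triflation followed by SN2 perhydrolysis with hydroperoxide anion inverts C6 from S to R, and the alkylperoxide anion then closes by a reversible 6-exo-trig intramolecular oxa-Michael addition through a chair with both substituents equatorial, which sets C3 as R in the trans-3,6-disubstituted 1,2-dioxane.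

**Step 11**
Reactants: 22 methyl 2-[(3R,6R)-6-{(2S,5R)-5-[(7Z,9E)-tetradeca-7,9,13-trien-1-yl]oxolan-2-yl}-1,2-dioxan-3-yl]acetate
Product: 23 2-[(3R,6R)-6-{(2S,5R)-5-[(7Z,9E)-tetradeca-7,9,13-trien-1-yl]oxolan-2-yl}-1,2-dioxan-3-yl]acetic acid
Conditions: LiOH (3 equiv), THF–H2O (3:1), 0 °C; then cold 1 M HCl to pH 3
Reagents that add atoms: lithium hydroxide, [Li+].[OH-]
Why: Saponification of the unhindered methyl ester at 0 °C is faster than base-induced cleavage of the dialkyl peroxide, and acidification gives the free acid with all four stereocentres and both diene geometries unchanged.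

**Compound list**
1 | 1-bromo-6-chlorohexane | ClCCCCCCBr | starting material
2 | (2S)-2-(but-3-en-1-yl)oxirane | C=CCC[C@H]1CO1 | starting material
3 | (6-chlorohexyl)magnesium bromide | ClCCCCCC[Mg]Br | intermediate
4 | (5R)-12-chlorododec-1-en-5-ol | C=CCC[C@H](O)CCCCCCCCl | intermediate
5 | [(2S,5R)-5-(7-chloroheptyl)oxolan-2-yl]methanol | ClCCCCCCC[C@@H]1CC[C@@H](CO)O1 | intermediate
6 | (2S,5R)-5-(7-chloroheptyl)oxolane-2-carbaldehyde | ClCCCCCCC[C@@H]1CC[C@@H](C=O)O1 | intermediate
7 | [2-(1,3-dioxan-2-yl)ethyl]magnesium bromide (0.5 M in THF) | Br[Mg]CCC1OCCCO1 | starting material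
8 | (1S)-1-[(2S,5R)-5-(7-chloroheptyl)oxolan-2-yl]-3-(1,3-dioxan-2-yl)propan-1-ol | ClCCCCCCC[C@@H]1CC[C@@H]([C@@H](O)CCC2OCCCO2)O1 | intermediate
9 | (1S)-3-(1,3-dioxan-2-yl)-1-[(2S,5R)-5-(7-iodoheptyl)oxolan-2-yl]propan-1-ol | ICCCCCCC[C@@H]1CC[C@@H]([C@@H](O)CCC2OCCCO2)O1 | intermediate
10 | (7-{(2R,5S)-5-[(1S)-3-(1,3-dioxan-2-yl)-1-hydroxypropyl]oxolan-2-yl}heptyl)triphenylphosphonium iodide | c1ccccc1[P+](c1ccccc1)(c1ccccc1)CCCCCCC[C@@H]1CC[C@@H]([C@@H](O)CCC2OCCCO2)O1.[I-] | intermediate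
11 | pent-4-enal | C=CCCC=O | starting material
12 | 2-(triphenyl-λ5-phosphanylidene)acetaldehyde | O=CC=P(c1ccccc1)(c1ccccc1)c1ccccc1 | starting material
13 | (2E)-hepta-2,6-dienal | C=CCC/C=C/C=O | intermediate
14 | sodium (1S)-3-(1,3-dioxan-2-yl)-1-{(2S,5R)-5-[7-(triphenyl-λ5-phosphanylidene)heptyl]oxolan-2-yl}propan-1-olate | c1ccccc1P(c1ccccc1)(c1ccccc1)=CCCCCCC[C@@H]1CC[C@@H]([C@@H]([O-])CCC2OCCCO2)O1.[Na+] | intermediate
15 | (1S)-3-(1,3-dioxan-2-yl)-1-{(2S,5R)-5-[(7Z,9E)-tetradeca-7,9,13-trien-1-yl]oxolan-2-yl}propan-1-ol | C=CCC/C=C/C=C\CCCCCC[C@@H]1CC[C@@H]([C@@H](O)CCC2OCCCO2)O1 | intermediate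
16 | (4S)-4-hydroxy-4-{(2S,5R)-5-[(7Z,9E)-tetradeca-7,9,13-trien-1-yl]oxolan-2-yl}butanal | C=CCC/C=C/C=C\CCCCCC[C@@H]1CC[C@@H]([C@@H](O)CCC=O)O1 | intermediate
17 | (5S)-5-{(2S,5R)-5-[(7Z,9E)-tetradeca-7,9,13-trien-1-yl]oxolan-2-yl}oxolan-2-ol (anomer mixture) | C=CCC/C=C/C=C\CCCCCC[C@@H]1CC[C@@H]([C@@H]2CCC(O)O2)O1 | intermediate
18 | methyl 2-(triphenyl-λ5-phosphanylidene)acetate | COC(=O)C=P(c1ccccc1)(c1ccccc1)c1ccccc1 | starting material
19 | methyl (2E,6S)-6-hydroxy-6-{(2S,5R)-5-[(7Z,9E)-tetradeca-7,9,13-trien-1-yl]oxolan-2-yl}hex-2-enoate | C=CCC/C=C/C=C\CCCCCC[C@@H]1CC[C@@H]([C@@H](O)CC/C=C/C(=O)OC)O1 | intermediate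
20 | methyl (2E,6S)-6-{(2S,5R)-5-[(7Z,9E)-tetradeca-7,9,13-trien-1-yl]oxolan-2-yl}-6-[(trifluoromethanesulfonyl)oxy]hex-2-enoate | C=CCC/C=C/C=C\CCCCCC[C@@H]1CC[C@@H]([C@@H](OS(=O)(=O)C(F)(F)F)CC/C=C/C(=O)OC)O1 | intermediate
21 | methyl (2E,6R)-6-hydroperoxy-6-{(2S,5R)-5-[(7Z,9E)-tetradeca-7,9,13-trien-1-yl]oxolan-2-yl}hex-2-enoate | C=CCC/C=C/C=C\CCCCCC[C@@H]1CC[C@@H]([C@H](OO)CC/C=C/C(=O)OC)O1 | intermediate
22 | methyl 2-[(3R,6R)-6-{(2S,5R)-5-[(7Z,9E)-tetradeca-7,9,13-trien-1-yl]oxolan-2-yl}-1,2-dioxan-3-yl]acetate | C=CCC/C=C/C=C\CCCCCC[C@@H]1CC[C@@H]([C@H]2CC[C@H](CC(=O)OC)OO2)O1 | intermediate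
23 | 2-[(3R,6R)-6-{(2S,5R)-5-[(7Z,9E)-tetradeca-7,9,13-trien-1-yl]oxolan-2-yl}-1,2-dioxan-3-yl]acetic acid | C=CCC/C=C/C=C\CCCCCC[C@@H]1CC[C@@H]([C@H]2CC[C@H](CC(=O)O)OO2)O1 | target

**Step count**
Total: 11 steps. Longest linear sequence: 10 steps (steps 1–5 and 7–11); step 6 is a one-step side branch.

**Three steps most likely to fail, with fallbacks**

Step 10 is the weakest step. SN2 perhydrolysis at a secondary carbon next to the THF oxygen can lose out to elimination, to participation of the ring oxygen, to double alkylation of H2O2 or to attack of hydroperoxide anion on the enoate, and the one-pot closure gives some cis-dioxane. The fallback sets out from 19 and comes back at 22. Compound 19 is triflated as before to 20, which is alkylated with the potassium salt (KOtBu, THF, 0 °C) of the mono-protected peroxide 2-hydroperoxy-2-methoxypropane F1, made beforehand by ozonolysis of 2,3-dimethylbut-2-ene in MeOH–CH2Cl2 at –78 °C. This gives, with inversion at C6, the chromatographically stable peroxyketal methyl (2E,6R)-6-[(2-methoxypropan-2-yl)peroxy]-6-{(2S,5R)-5-[(7Z,9E)-tetradeca-7,9,13-trien-1-yl]oxolan-2-yl}hex-2-enoate F2. Aqueous AcOH–THF at rt unmasks hydroperoxide 21, which is now isolated and cyclised on its own with Et2NH in CF3CH2OH to 22. This replaces direct perhydrolysis by a protected-peroxide transfer in which neither double alkylation nor free hydroperoxide anion can arise, and it lets the ring closure be run and equilibrated separately.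

Step 4 may give a poor threo:erythro ratio, because the THF that comes with the Grignard solution weakens the chelate. The fallback sets out from 6 and comes back at 8. Compound 7 is added to 6 in THF at –78 °C without any attempt at control, giving 8 mixed with its carbinol epimer (1R)-1-[(2S,5R)-5-(7-chloroheptyl)oxolan-2-yl]-3-(1,3-dioxan-2-yl)propan-1-ol F3. The mixture is oxidised with Dess–Martin periodinane to the single ketone 1-[(2S,5R)-5-(7-chloroheptyl)oxolan-2-yl]-3-(1,3-dioxan-2-yl)propan-1-one F4. Reduction with LiBH(sec-Bu)3 in THF at –78 °C then follows the Felkin–Anh course (hydride anti to the ring C–O bond) and gives the threo alcohol 8. The C6 centre is thus set by reagent-controlled ketone reduction instead of by the C–C bond formation.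

Step 7 may give an inseparable share of the (7E,9E)-diene, or a sluggish ylide because of the neighbouring alkoxide. The fallback sets out from 8 and comes back at 15. Compound 8 is converted into iodide 9 (NaI, acetone, reflux; here isolated), and Kornblum oxidation (DMSO, NaHCO3, 100 °C) gives the aldehyde 7-{(2R,5S)-5-[(1S)-3-(1,3-dioxan-2-yl)-1-hydroxypropyl]oxolan-2-yl}heptanal F5. Stork–Zhao olefination with (iodomethyl)triphenylphosphonium iodide and NaN(SiMe3)2 (2.2 equiv) in THF–DMPU at –78 °C gives the vinyl iodide (1S)-3-(1,3-dioxan-2-yl)-1-{(2S,5R)-5-[(7Z)-8-iodooct-7-en-1-yl]oxolan-2-yl}propan-1-ol F6. Its coupling partner is 2-[(1E)-hexa-1,5-dien-1-yl]-4,4,5,5-tetramethyl-1,3,2-dioxaborolane F7, made from hex-1-en-5-yne and pinacolborane with catalytic Cp2Zr(H)Cl. Stereoretentive Suzuki–Miyaura coupling of F6 and F7 (PdCl2(dppf), [1,1'-bis(diphenylphosphino)ferrocene]dichloropalladium, divalent palladium precatalyst; aqueous K3PO4, THF, 45 °C) gives 15. Each alkene geometry is then fixed separately before the two halves are joined, and no peroxide is yet present to interfere with palladium.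

**Further compounds**
F1 | step 10 | 2-hydroperoxy-2-methoxypropane | COC(C)(C)OO
F2 | step 10 | methyl (2E,6R)-6-[(2-methoxypropan-2-yl)peroxy]-6-{(2S,5R)-5-[(7Z,9E)-tetradeca-7,9,13-trien-1-yl]oxolan-2-yl}hex-2-enoate | C=CCC/C=C/C=C\CCCCCC[C@@H]1CC[C@@H]([C@H](OOC(C)(C)OC)CC/C=C/C(=O)OC)O1
F3 | step 4 | (1R)-1-[(2S,5R)-5-(7-chloroheptyl)oxolan-2-yl]-3-(1,3-dioxan-2-yl)propan-1-ol | ClCCCCCCC[C@@H]1CC[C@@H]([C@H](O)CCC2OCCCO2)O1
F4 | step 4 | 1-[(2S,5R)-5-(7-chloroheptyl)oxolan-2-yl]-3-(1,3-dioxan-2-yl)propan-1-one | ClCCCCCCC[C@@H]1CC[C@@H](C(=O)CCC2OCCCO2)O1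
F5 | step 7 | 7-{(2R,5S)-5-[(1S)-3-(1,3-dioxan-2-yl)-1-hydroxypropyl]oxolan-2-yl}heptanal | O=CCCCCCC[C@@H]1CC[C@@H]([C@@H](O)CCC2OCCCO2)O1
F6 | step 7 | (1S)-3-(1,3-dioxan-2-yl)-1-{(2S,5R)-5-[(7Z)-8-iodooct-7-en-1-yl]oxolan-2-yl}propan-1-ol | I/C=C\CCCCCC[C@@H]1CC[C@@H]([C@@H](O)CCC2OCCCO2)O1
F7 | step 7 | 2-[(1E)-hexa-1,5-dien-1-yl]-4,4,5,5-tetramethyl-1,3,2-dioxaborolane | C=CCC/C=C/B1OC(C)(C)C(C)(C)O1
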